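**Strategy.** Ring A of the target is a 1,4-quinone (C1 acetoxy, C2 aryl, C3 carbonyl, C4 hydroxy, C5 aryl, C6 carbonyl). The aryl carbons C2 and C5 are para and frame the oxygenated pair C3–C4, while C6–C1 is a second oxygenated two-carbon unit. Ring A is therefore built from a 2,5-diaryl-3,4-bis(benzyloxy)cyclopentadienone (C2 to C5) and a 1,2-diborylalkyne (C6, C1). One thermal cycloaddition with loss of carbon monoxide forms bonds C1–C2 and C5–C6 and the hexasubstituted benzene. Benzyl ethers on both ring oxygens and both phenols allow a single hydrogenolysis to finish the synthesis after boron-to-oxygen exchange and monoacetylation, with no hydroxide step.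

Key step: step 4

Remark: 9 is taken as a purchasable reagent; compounds 2, 5, 6 and 7 each have one enolisable C–H stereocentre, are racemic and are drawn without a descriptor, and that centre is erased within steps 1 to 3.

Step 1
Reactants: 1 4-(benzyloxy)phenylacetic acid (two molecules)
Product: 3 1,3-bis[4-(benzyloxy)phenyl]propan-2-one, via keto acid 2 (not isolated)
Conditions: DCC (1.0 equiv), DMAP (0.25 equiv), CH2Cl2, rt
Reagents that add atoms: none
Why: Carbodiimide activation and DMAP-promoted Claisen-type C-acylation join two acyl units, and the β-keto acid 2 loses carbon dioxide in the flask, which is the established decarboxylative self-condensation of arylacetic acids to 1,3-diarylacetones.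

Step 2
Reactants: 3 1,3-bis[4-(benzyloxy)phenyl]propan-2-one; 4 diethyl oxalate
Product: 6 2,5-bis[4-(benzyloxy)phenyl]-4-hydroxycyclopent-4-ene-1,3-dione (enol of the 3,5-diarylcyclopentane-1,2,4-trione), via diketo ester 5 (not isolated)
Conditions: NaOEt (2.2 equiv), EtOH, reflux; then aq. HCl
Reagents that add atoms: none
Why: A double Claisen condensation (acylation of one benzylic carbon, then Dieckmann-type closure at the other) is driven by the stabilised enolate of the cyclic trione, the classical reaction of dibenzyl ketones with oxalic esters; the single C–H centre of 6 is enolisable and racemic.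

Step 3
Reactants: 6 2,5-bis[4-(benzyloxy)phenyl]-4-hydroxycyclopent-4-ene-1,3-dione
Product: 8 3,4-bis(benzyloxy)-2,5-bis[4-(benzyloxy)phenyl]cyclopenta-2,4-dien-1-one, via monobenzyl enol ether 7 (not isolated)
Conditions: BnOH (6 equiv), TsOH·H2O (0.1 equiv), toluene, reflux, Dean–Stark
Reagents that add atoms: benzyl alcohol, OCc1ccccc1
Why: Acid-catalysed enol etherification with azeotropic removal of water (the vinylogous Fischer esterification of cyclic 1,3-diones and diosphenols) forms each C–O bond at a ring carbon by addition–elimination, so C-benzylation cannot occur, and because the exchange is reversible the bis-ether with both alkoxy groups conjugated to the C1 carbonyl (the 3,4-isomer) should accumulate.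

Step 4
Reactants: 8 3,4-bis(benzyloxy)-2,5-bis[4-(benzyloxy)phenyl]cyclopenta-2,4-dien-1-one; 9 1,2-bis(4,4,5,5-tetramethyl-1,3,2-dioxaborolan-2-yl)ethyne
Product: 11 2,2'-{4,5-bis(benzyloxy)-3,6-bis[4-(benzyloxy)phenyl]-1,2-phenylene}bis(4,4,5,5-tetramethyl-1,3,2-dioxaborolane), via bridged ketone 10 (not isolated)
Conditions: 9 (1.5 equiv), mesitylene, 175 °C, sealed tube, argon
Reagents that add atoms: none
Why: Ring strain holds the diene of 8 in the cisoid geometry, and its aryl-bearing termini (C2 and C5 of the dienone) bond to the alkyne carbons of 9 from one face in a concerted thermal [4+2] cycloaddition that gives the bicyclo[2.2.1]heptadien-7-one 10, the benzyloxy donors at C3 and C4 raising the diene HOMO towards the boron-lowered alkyne LUMO. The one-carbon bridge of 10 is then expelled as carbon monoxide in a cheletropic step that is irreversible and paid for by aromatisation. The closest known reaction type is the Diels–Alder/decarbonylation of tetrasubstituted cyclopentadienones with alkynes, alkynylboronic esters among them. The benzene ring of 11 is closed intermolecularly by the cycloaddition, both new C–C bonds (C1–C2 and C5–C6 of ring A) forming in the same event. No stereocentre is created in 11, since the two bridgehead centres of 10 are fixed as the meso pair by the bicyclic frame and vanish with the bridge. Regioselectivity is not an issue because each partner has a mirror plane through the reacting atoms; the step needs cross-addition in place of dienone self-dimerisation, which the tetrasubstitution of 8, the excess of 9 and the reversibility of any dimer at this temperature should secure, while the neutral conditions leave benzyl ethers and pinacol boronates untouched.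

Step 5
Reactants: 11 2,2'-{4,5-bis(benzyloxy)-3,6-bis[4-(benzyloxy)phenyl]-1,2-phenylene}bis(4,4,5,5-tetramethyl-1,3,2-dioxaborolane)
Product: 13 4,5-bis(benzyloxy)-3,6-bis[4-(benzyloxy)phenyl]benzene-1,2-diol, via hydroxy boronate 12 (not isolated)
Conditions: NaBO3·4H2O (2.5 equiv), THF/H2O (degassed), 0 °C to rt, argon
Reagents that add atoms: sodium perborate, [Na+].[O-]OB=O
Why: Perborate adds a peroxide oxygen to each boron and the aryl carbon migrates from boron to oxygen at the same ring position (oxidative hydroxydeboronation of arylboronic esters), the mild stoichiometric oxidant under argon being chosen so that the electron-rich catechol is not carried on to a quinone.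

Step 6
Reactants: 13 4,5-bis(benzyloxy)-3,6-bis[4-(benzyloxy)phenyl]benzene-1,2-diol
Product: 15 3,4-bis(benzyloxy)-2,5-bis[4-(benzyloxy)phenyl]-6-hydroxyphenyl acetate, via cyclic orthoacetate 14 (not isolated)
Conditions: MeC(OMe)3 (3 equiv), PPTS (cat.), toluene, 80 °C, argon; then AcOH/H2O/THF, rt
Reagents that add atoms: trimethyl orthoacetate, COC(C)(OC)OC; water, O
Why: Acid-catalysed orthoester exchange ties both phenols into a 2-methoxy-2-methyl-1,3-benzodioxole, and its mild acidic hydrolysis through the 1,3-benzodioxol-2-ylium ion and the hemiorthoester should open to the monoacetate (the orthoester method for monoacylation of 1,2-diols), so no diacetate can form and the symmetry of 13 makes the choice of oxygen irrelevant.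

Step 7
Reactants: 15 3,4-bis(benzyloxy)-2,5-bis[4-(benzyloxy)phenyl]-6-hydroxyphenyl acetate
Product: 17 4-hydroxy-2,5-bis(4-hydroxyphenyl)-3,6-dioxocyclohexa-1,4-dien-1-yl acetate (target), via leuco acetate 16 (not isolated)
Conditions: H2 (1 atm), Pd/C, EtOAc/THF, rt; filter; then air, rt
Reagents that add atoms: none
Why: Catalytic hydrogenolysis should cleave all four aryl benzyl ethers while the aryl acetate is inert in the non-nucleophilic solvent, and the hydroxyhydroquinone 16 is then autoxidised by air to the hydroxy-1,4-quinone, the only para-quinone the acetate position allows; a 1,2-acetyl shift in 16 would be degenerate because it regenerates the same compound.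

**Compound list**

1 | 4-(benzyloxy)phenylacetic acid | OC(=O)Cc1ccc(OCc2ccccc2)cc1 | starting material
2 | 2,4-bis[4-(benzyloxy)phenyl]-3-oxobutanoic acid (racemic) | OC(=O)C(c1ccc(OCc2ccccc2)cc1)C(=O)Cc1ccc(OCc2ccccc2)cc1 | intermediate
3 | 1,3-bis[4-(benzyloxy)phenyl]propan-2-one | O=C(Cc1ccc(OCc2ccccc2)cc1)Cc1ccc(OCc2ccccc2)cc1 | intermediate
4 | diethyl oxalate | CCOC(=O)C(=O)OCC | starting material
5 | ethyl 3,5-bis[4-(benzyloxy)phenyl]-2,4-dioxopentanoate (racemic) | CCOC(=O)C(=O)C(c1ccc(OCc2ccccc2)cc1)C(=O)Cc1ccc(OCc2ccccc2)cc1 | intermediate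
6 | 2,5-bis[4-(benzyloxy)phenyl]-4-hydroxycyclopent-4-ene-1,3-dione (enol of the cyclopentane-1,2,4-trione; racemic) | O=C1C(c2ccc(OCc3ccccc3)cc2)C(=O)C(O)=C1c1ccc(OCc2ccccc2)cc1 | intermediate
7 | 4-(benzyloxy)-2,5-bis[4-(benzyloxy)phenyl]cyclopent-4-ene-1,3-dione (racemic) | O=C1C(c2ccc(OCc3ccccc3)cc2)C(=O)C(OCc2ccccc2)=C1c1ccc(OCc2ccccc2)cc1 | intermediate
8 | 3,4-bis(benzyloxy)-2,5-bis[4-(benzyloxy)phenyl]cyclopenta-2,4-dien-1-one | O=C1C(c2ccc(OCc3ccccc3)cc2)=C(OCc2ccccc2)C(OCc2ccccc2)=C1c1ccc(OCc2ccccc2)cc1 | intermediate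
9 | 1,2-bis(4,4,5,5-tetramethyl-1,3,2-dioxaborolan-2-yl)ethyne | CC1(C)OB(C#CB2OC(C)(C)C(C)(C)O2)OC1(C)C | starting material
10 | 2,3-bis(benzyloxy)-1,4-bis[4-(benzyloxy)phenyl]-5,6-bis(4,4,5,5-tetramethyl-1,3,2-dioxaborolan-2-yl)bicyclo[2.2.1]hepta-2,5-dien-7-one (meso; bridgeheads fixed by the bicycle) | O=C1[C@]2(c3ccc(OCc4ccccc4)cc3)C(B3OC(C)(C)C(C)(C)O3)=C(B3OC(C)(C)C(C)(C)O3)[C@@]1(c3ccc(OCc4ccccc4)cc3)C(OCc3ccccc3)=C2OCc1ccccc1 | intermediate
11 | 2,2'-{4,5-bis(benzyloxy)-3,6-bis[4-(benzyloxy)phenyl]-1,2-phenylene}bis(4,4,5,5-tetramethyl-1,3,2-dioxaborolane) | CC1(C)OB(OC1(C)C)c1c(B2OC(C)(C)C(C)(C)O2)c(-c2ccc(OCc3ccccc3)cc2)c(OCc2ccccc2)c(OCc2ccccc2)c1-c1ccc(OCc2ccccc2)cc1 | intermediate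
12 | 3,4-bis(benzyloxy)-2,5-bis[4-(benzyloxy)phenyl]-6-(4,4,5,5-tetramethyl-1,3,2-dioxaborolan-2-yl)phenol | Oc1c(B2OC(C)(C)C(C)(C)O2)c(-c2ccc(OCc3ccccc3)cc2)c(OCc2ccccc2)c(OCc2ccccc2)c1-c1ccc(OCc2ccccc2)cc1 | intermediate
13 | 4,5-bis(benzyloxy)-3,6-bis[4-(benzyloxy)phenyl]benzene-1,2-diol | Oc1c(O)c(-c2ccc(OCc3ccccc3)cc2)c(OCc2ccccc2)c(OCc2ccccc2)c1-c1ccc(OCc2ccccc2)cc1 | intermediate
14 | 5,6-bis(benzyloxy)-4,7-bis[4-(benzyloxy)phenyl]-2-methoxy-2-methyl-1,3-benzodioxole | COC1(C)Oc2c(O1)c(-c1ccc(OCc3ccccc3)cc1)c(OCc1ccccc1)c(OCc1ccccc1)c2-c1ccc(OCc2ccccc2)cc1 | intermediate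
15 | 3,4-bis(benzyloxy)-2,5-bis[4-(benzyloxy)phenyl]-6-hydroxyphenyl acetate | CC(=O)Oc1c(O)c(-c2ccc(OCc3ccccc3)cc2)c(OCc2ccccc2)c(OCc2ccccc2)c1-c1ccc(OCc2ccccc2)cc1 | intermediate
16 | 2,4,5-trihydroxy-3,6-bis(4-hydroxyphenyl)phenyl acetate | CC(=O)Oc1c(O)c(-c2ccc(O)cc2)c(O)c(O)c1-c1ccc(O)cc1 | intermediate
17 | 4-hydroxy-2,5-bis(4-hydroxyphenyl)-3,6-dioxocyclohexa-1,4-dien-1-yl acetate | CC(=O)OC1=C(c2ccc(O)cc2)C(=O)C(O)=C(c2ccc(O)cc2)C1=O | target

**Total step count:** 7. **Longest linear sequence:** 7 steps (from 1).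

**Steps most likely to fail**

Step 4. The cycloaddition at the hindered diborylalkyne may be slower than thermal loss of boron or decomposition of the benzyloxy dienone. The fallback delivers the two oxygenated carbons with vinylene carbonate, a small and thermally robust dienophile, and oxidises afterwards. It sets out from 8. Heating with vinylene carbonate (o-xylene, about 180 °C, sealed tube) should give the endo adduct 5,6-bis(benzyloxy)-4,7-bis[4-(benzyloxy)phenyl]-3a,4,7,7a-tetrahydro-4,7-methano-1,3-benzodioxole-2,8-dione F1. This should lose carbon monoxide in the same flask to give cis-5,6-bis(benzyloxy)-4,7-bis[4-(benzyloxy)phenyl]-3a,7a-dihydro-1,3-benzodioxol-2-one F2. Dehydrogenation with DDQ (toluene, rt to 60 °C) would give 5,6-bis(benzyloxy)-4,7-bis[4-(benzyloxy)phenyl]-1,3-benzodioxol-2-one F3. Hydrolysis of the aryl carbonate (aq. LiOH, degassed THF, 0 °C, then dilute HCl) would release catechol 13, where the route is rejoined at step 6.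

Step 3. The second condensation may stall at the mono-ether because forming the cross-conjugated dienone is uphill, or the acid may start to transfer benzyl groups from the aryl ethers. The fallback makes each C–O bond at the benzylic carbon by irreversible alkylation. It sets out from 6. Two successive Mitsunobu O-alkylations with benzyl alcohol (PPh3, DIAD, THF, 0 °C to rt) would pass through 7 and return to the route at 8, without acid or heat. This fallback makes no compound outside the list (F0).

Step 6. Orthoester exchange at the crowded catechol may be incomplete, or the hydrolysis may open the orthoester so that the catechol is returned. The fallback acylates exhaustively and then removes one acyl group. It sets out from 13. Acetylation (Ac2O, pyridine, DMAP cat., CH2Cl2, argon) should give 4,5-bis(benzyloxy)-3,6-bis[4-(benzyloxy)phenyl]-1,2-phenylene diacetate F4. Aminolysis with one equivalent of pyrrolidine (THF, 0 °C) should then remove one acetyl group. The phenol set free is hydrogen-bonded to the neighbouring ester and, once partly deprotonated by the amine, makes that ester a much poorer acyl donor, so the reaction should stop at 15, where the route is rejoined.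

**Further compounds**

F1 | step 4 | 5,6-bis(benzyloxy)-4,7-bis[4-(benzyloxy)phenyl]-3a,4,7,7a-tetrahydro-4,7-methano-1,3-benzodioxole-2,8-dione (endo) | O=C1[C@]2(c3ccc(OCc4ccccc4)cc3)[C@H]3OC(=O)O[C@H]3[C@@]1(c1ccc(OCc3ccccc3)cc1)C(OCc1ccccc1)=C2OCc1ccccc1
F2 | step 4 | cis-5,6-bis(benzyloxy)-4,7-bis[4-(benzyloxy)phenyl]-3a,7a-dihydro-1,3-benzodioxol-2-one | O=C1O[C@H]2C(c3ccc(OCc4ccccc4)cc3)=C(OCc3ccccc3)C(OCc3ccccc3)=C(c3ccc(OCc4ccccc4)cc3)[C@H]2O1
F3 | step 4 | 5,6-bis(benzyloxy)-4,7-bis[4-(benzyloxy)phenyl]-1,3-benzodioxol-2-one | O=C1Oc2c(O1)c(-c1ccc(OCc3ccccc3)cc1)c(OCc1ccccc1)c(OCc1ccccc1)c2-c1ccc(OCc2ccccc2)cc1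
F0 | step 3 | none | none
F4 | step 6 | 4,5-bis(benzyloxy)-3,6-bis[4-(benzyloxy)phenyl]-1,2-phenylene diacetate | CC(=O)Oc1c(OC(C)=O)c(-c2ccc(OCc3ccccc3)cc2)c(OCc2ccccc2)c(OCc2ccccc2)c1-c1ccc(OCc2ccccc2)cc1
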